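All runs are calculated for an exercise; noise was put on by code.

**Early readings.** At early times the right-handed substrate leads in both earlier runs, and the lead stays small while the two substrates together shrink. This looks like a dynamic kinetic resolution: we take it that the free catalyst uses the left-handed substrate faster while the racemization catalyst replenishes it from the right-handed one.

| flask | left-handed substrate | right-handed substrate | coupling partner | free catalyst | racemization catalyst | added ligand | remark | time |
|---|---|---|---|---|---|---|---|---|
| alder | 0.30 M | 0.30 M | 3 equiv | 0.11 mol% | 0.28 mol% | 0.43 mM | run made earlier |  |
| maple | 0.30 M | 0.30 M | 3 equiv | 0.23 mol% | 0.28 mol% | 0.43 mM | run made earlier |  |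
| ochre | 0.30 M | 0.30 M | 3.00 equiv | 0.15 mol% | 0.28 mol% | 0.43 mM |  | 2.0 h |
| violet | 0.30 M | 0.30 M | 3.00 equiv | 0.08 mol% | 0.28 mol% | 0.43 mM |  | 2.0 h |

- alder (time / min: right-handed substrate / %, left-handed substrate / %): 6.00: 49.0, 45.6; 12.0: 45.1, 41.9; 20.0: 42.7, 38.2; 30.0: 38.1, 35.8; 50.0: 32.5, 30.7; 80.0: 26.9, 26.3
- maple (time / min: right-handed substrate / %, left-handed substrate / %): 6.00: 45.3, 41.4; 12.0: 41.4, 36.1; 20.0: 35.5, 31.9; 30.0: 30.6, 26.7; 50.0: 22.5, 20.9; 80.0: 15.9, 14.2

(readings scatter by 0.5 percentage points)

- free catalyst is single-handed; left-handed substrate and right-handed substrate are mirror images of each other, charged as a racemate, each of them at the stated concentration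
- an excess is the difference of the two amounts in percent of their sum
- an excess is below zero if the other one leads

- which of the two ends with the higher excess of right-handed substrate over left-handed substrate among what is left of the two ("neither" if they lie within 2 percentage points) (ochre / violet / neither)
- excess of right-handed substrate over left-handed substrate among what is left of the two at the end, ochre
- excess of right-handed substrate over left-handed substrate among what is left of the two at the end, violet

**The choice.** We must choose the free catalyst loading for the next run. If ochre and violet end within 2 percentage points, we charge ochre's loading for speed and leave the racemization catalyst and added ligand as they are.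

**The lag.** Summed over each run's readings, the excess is 3.49% in alder and 5.52% in maple. From first reading to last, the two substrates together shrink at a fractional rate of 0.467 h⁻¹ in alder and 0.858 h⁻¹ in maple. Dividing excess by rate gives 4.49 min and 3.86 min, as readings with their scatter. Both runs carry the same racemization catalyst and added ligand, so we average. This mean, 4.17 min, is our lag, the excess divided by the fractional rate of shrinking. It is much shorter than 69.9 min, the inverse of maple's rate, so we expect the excess to follow the rate of the moment.

**Our reckoning.** From 30.0 min to 80.0 min the fractional rates read 0.394 h⁻¹ in alder and 0.773 h⁻¹ in maple, lower than the whole-run values, so the fractional rate appears to fall. Scaled by free catalyst loading and averaged, they give 0.521 h⁻¹ for ochre and 0.278 h⁻¹ for violet. Times the lag, that is 3.62% and 1.93%, a gap of 1.7 points, smaller than 2 points. We expect the rate to fall further, so we take both as high estimates, commit to no difference, and charge ochre.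

**Forecast, result.** The forecast says neither, with 3% for ochre (1.5% to 4.8%) and 1.7% for violet (0.7% to 3%), both under our estimates, holding that “the excess is roughly proportional to free catalyst”. The flask gives neither: ochre 2.57%, violet 1.67%.

    coupling partner + free catalyst + left-handed substrate → free catalyst + left-handed product (k = 3490 L² mol⁻² h⁻¹)
    free catalyst → spent catalyst (k = 0.150 h⁻¹)
    coupling partner + free catalyst + right-handed substrate → free catalyst + right-handed product (k = 1160 L² mol⁻² h⁻¹)
    left-handed product ⇌ right-handed product (k = 0.182 h⁻¹)
    racemization catalyst + added ligand ⇌ idle complex, settled at all times (K = 71000 L mol⁻¹)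
    left-handed substrate + racemization catalyst ⇌ right-handed substrate + racemization catalyst, rate k6*[racemization catalyst]*[left-handed substrate] forward; the back reaction follows from the equilibrium constant (k = 9140 L mol⁻¹ h⁻¹)

**Lag tested.** The lag belongs to racemization: with that step taken away, ochre ends at 53.0% instead of 2.57%. The neighbour of violet charged with 0.11 mol% of racemization catalyst has 9.65% of it unbound, against 50.5% in violet. The neighbour's unbound amount is therefore smaller by a factor of 13.3, and if the lag grows by that factor, our lag becomes 55.5 min. Violet's 1.67% scaled by that factor gives 22.2%, and the neighbour ends at 19.0%.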